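**Retrosynthetic overview**

1. The target is the O8‑isovanillate of (4R,5R,6R,7R,8R)‑4,5‑epoxygermacr‑1(10)E‑ene‑6,8‑diol; esterification at O8, saturation of the C7 branch and desilylation are end‑game operations.
2. Key disconnection: C7–C8 of the ten‑membered carbocycle. The enabling feature is that carbinol C8 is bonded to C7, whose isopropyl group (C11, C12, C13) is a hydrogenated isopropenyl group; C8(OH)–C7–C11=C12 is therefore a homoallylic alcohol, and the ring closes by intramolecular allylation of a C8 aldehyde by a C12–C11–C7 allyl metal, with O6 on the neighbouring C6 steering the face.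
3. The open chain is a head‑to‑tail C15 chain that already holds the E alkene C1=C10 and the 4,5‑oxirane. C1–C6, C9, C10, C14 and C15 come from geranyl acetate (C9 is its E‑methyl group); C8 is added by Wittig methylenation and oxygenated late by hydroboration of the terminal diene.
4. C7 and C11–C13 come from a C4 linchpin, (E)‑3‑iodo‑2‑methylallyl benzoate, which bonds to C6 as an alkenyl nucleophile and later to C8 as an allyl nucleophile.
5. Stereocentres: C4/C5 by Sharpless epoxidation, C6 by Felkin–Anh addition, C7/C8 in the ring closure. Rings form in the order oxirane (step 5), then the ten‑membered ring (step 13); the arene is bought as isovanillic acid.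

Key step: step 13

Remark: germacrane atom labels are used throughout, also for open‑chain intermediates (ring C1–C10, E alkene C1=C10, C14 on C10, C15 on C4, branch C11–C13 on C7). The C7 descriptor reads S in the silyl ethers 19, 20 and 24 and R in the target, although the spatial arrangement is the same.

**Route**

Step 1
Reactants: 1 geranyl acetate
Product: 2 (2E,6E)-8-hydroxy-3,7-dimethylocta-2,6-dien-1-yl acetate
Conditions: SeO2 (cat.), t-BuOOH, salicylic acid (cat.), CH2Cl2, rt
Reagents that add atoms: tert-butyl hydroperoxide, CC(C)(C)OO (terminal oxygen source; SeO2, O=[Se]=O, transfers the oxygen and is regenerated)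
Why: Riley allylic oxidation (ene reaction of SeO2, then [2,3]-sigmatropic shift) should attack the E-methyl group of the electron-richer terminal alkene, the allylic acetate deactivating the other alkene, so that the new CH2OH (C9) stands E to the chain.

Step 2
Reactants: 2 (2E,6E)-8-hydroxy-3,7-dimethylocta-2,6-dien-1-yl acetate
Product: 3 (2E,6E)-3,7-dimethyl-8-oxoocta-2,6-dien-1-yl acetate
Conditions: MnO2, CH2Cl2, rt
Reagents that add atoms: none
Why: MnO2 oxidation is selective for allylic alcohols and should give the enal without touching the acetate or the alkene geometry.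

Step 3
Reactants: 3 (2E,6E)-3,7-dimethyl-8-oxoocta-2,6-dien-1-yl acetate
Product: 4 (2E,6E)-3,7-dimethylnona-2,6,8-trien-1-yl acetate
Conditions: Ph3PCH3Br, KN(SiMe3)2, THF, −78 °C to 0 °C
Reagents that add atoms: methyltriphenylphosphonium bromide, C[P+](c1ccccc1)(c1ccccc1)c1ccccc1.[Br-]
Why: Wittig methylenation of the enal by the non-stabilised ylide is much faster than attack on the acetate at low temperature and adds C8 as the terminus of a 1,3-diene.

Step 4
Reactants: 4 (2E,6E)-3,7-dimethylnona-2,6,8-trien-1-yl acetate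
Product: 5 (2E,6E)-3,7-dimethylnona-2,6,8-trien-1-ol
Conditions: K2CO3 (cat.), MeOH, 0 °C to rt
Reagents that add atoms: none
Why: Base-catalysed transesterification (methanolysis) frees the allylic alcohol that is needed to direct the epoxidation.

Step 5
Reactants: 5 (2E,6E)-3,7-dimethylnona-2,6,8-trien-1-ol
Product: 6 [(2R,3R)-3-methyl-3-[(3E)-4-methylhexa-3,5-dien-1-yl]oxiran-2-yl]methanol
Conditions: Ti(OiPr)4 (cat.), diethyl (2S,3S)-tartrate [the (−) enantiomer] (cat.), t-BuOOH, 4 Å molecular sieves, CH2Cl2, −20 °C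
Reagents that add atoms: tert-butyl hydroperoxide, CC(C)(C)OO
Why: Sharpless asymmetric epoxidation acts only on the allylic-alcohol alkene, and the (−)-tartrate should deliver oxygen to the face that gives the (2R,3R) oxirane (geraniol-type substrates give the 2S,3S series with the (+)-tartrate), which sets C4 and C5 while the diene stays untouched.

Step 6
Reactants: 6 [(2R,3R)-3-methyl-3-[(3E)-4-methylhexa-3,5-dien-1-yl]oxiran-2-yl]methanol
Product: 7 (2S,3R)-3-methyl-3-[(3E)-4-methylhexa-3,5-dien-1-yl]oxirane-2-carbaldehyde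
Conditions: Dess–Martin periodinane, pyridine, CH2Cl2, 0 °C to rt
Reagents that add atoms: none
Why: Buffered Dess–Martin oxidation should give the epoxy aldehyde without opening the oxirane, and the α-carbon, being an oxirane carbon, does not epimerise (the descriptor changes only because of priorities).

Step 7
Reactants: 8 prop-2-yn-1-ol
Product: 10 (2E)-3-iodo-2-methylprop-2-en-1-ol, via alkenylalane 9 (not isolated)
Conditions: AlMe3, Cp2ZrCl2 (cat.), CH2Cl2, 0 °C to rt; then I2, THF, −30 °C to 0 °C; aq. K2CO3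
Reagents that add atoms: trimethylaluminium, C[Al](C)C; iodine, II
Why: Zirconium-catalysed carboalumination (Negishi) adds methyl and aluminium syn across the alkyne with aluminium on the terminal carbon, and iodinolysis with retention gives the E iodoalkene.

Step 8
Reactants: 10 (2E)-3-iodo-2-methylprop-2-en-1-ol
Product: 11 (2E)-3-iodo-2-methylprop-2-en-1-yl benzoate
Conditions: BzCl, Et3N, DMAP (cat.), CH2Cl2, 0 °C
Reagents that add atoms: benzoyl chloride, O=C(Cl)c1ccccc1
Why: Standard acylation of the primary allylic alcohol; the benzoate is the leaving group for the later π-allylpalladium formation and should survive the chromium, borane and periodinane steps.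

Step 9
Reactants: 7 (2S,3R)-3-methyl-3-[(3E)-4-methylhexa-3,5-dien-1-yl]oxirane-2-carbaldehyde; 11 (2E)-3-iodo-2-methylprop-2-en-1-yl benzoate
Product: 12 (2E,4R)-4-hydroxy-2-methyl-4-[(2R,3R)-3-methyl-3-[(3E)-4-methylhexa-3,5-dien-1-yl]oxiran-2-yl]but-2-en-1-yl benzoate
Conditions: CrCl2, NiCl2 (cat., kept at 1 mol % or less), DMSO, rt; aq. NH4Cl
Reagents that add atoms: none
Why: Nozaki–Hiyama–Kishi coupling, in which the alkenylchromium formed with retention of the E geometry adds to the aldehyde in the presence of benzoate, oxirane and diene (epoxy aldehydes tolerate CrCl2, as in Takai olefination), and Felkin–Anh attack anti to the oxirane C–O bond should favour the (R)-carbinol at C6 (anti epoxy alcohol), the minor epimer being removed by chromatography.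

Step 10
Reactants: 12 (2E,4R)-4-hydroxy-2-methyl-4-[(2R,3R)-3-methyl-3-[(3E)-4-methylhexa-3,5-dien-1-yl]oxiran-2-yl]but-2-en-1-yl benzoate
Product: 13 (2E,4R)-2-methyl-4-[(2R,3R)-3-methyl-3-[(3E)-4-methylhexa-3,5-dien-1-yl]oxiran-2-yl]-4-(triethylsilyloxy)but-2-en-1-yl benzoate
Conditions: Et3SiCl, imidazole, DMF, 0 °C
Reagents that add atoms: chlorotriethylsilane, CC[Si](Cl)(CC)CC
Why: Silylation of the secondary alcohol masks O6 through the oxidation and organometallic steps as a triethylsilyl ether that buffered fluoride can remove at the end, and it makes O6 the stereoelectronic control element of the ring closure.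

Step 11
Reactants: 13 (2E,4R)-2-methyl-4-[(2R,3R)-3-methyl-3-[(3E)-4-methylhexa-3,5-dien-1-yl]oxiran-2-yl]-4-(triethylsilyloxy)but-2-en-1-yl benzoate
Product: 15 (2E,4R)-4-[(2R,3R)-3-[(3E)-6-hydroxy-4-methylhex-3-en-1-yl]-3-methyloxiran-2-yl]-2-methyl-4-(triethylsilyloxy)but-2-en-1-yl benzoate, via alkylborane 14 (not isolated)
Conditions: 9-BBN, THF, 0 °C to rt; then NaBO3·4H2O, H2O, rt
Reagents that add atoms: sodium perborate, [Na+].[Na+].O[B-]1(O)OO[B-](O)(O)OO1
Why: Hydroboration with bulky 9-BBN should occur only at the monosubstituted terminal alkene of the diene (boron on C8, anti-Markovnikov) and not at the trisubstituted alkenes, and mild perborate oxidation gives the homoallylic primary alcohol with benzoate, oxirane and silyl ether intact.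

Step 12
Reactants: 15 (2E,4R)-4-[(2R,3R)-3-[(3E)-6-hydroxy-4-methylhex-3-en-1-yl]-3-methyloxiran-2-yl]-2-methyl-4-(triethylsilyloxy)but-2-en-1-yl benzoate
Product: 16 (2E,4R)-2-methyl-4-[(2R,3R)-3-methyl-3-[(3E)-4-methyl-6-oxohex-3-en-1-yl]oxiran-2-yl]-4-(triethylsilyloxy)but-2-en-1-yl benzoate
Conditions: Dess–Martin periodinane, pyridine, CH2Cl2, 0 °C; used at once
Reagents that add atoms: none
Why: Buffered Dess–Martin oxidation gives the β,γ-unsaturated C8 aldehyde under neutral conditions that should not move the C1=C10 alkene into conjugation.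

Step 13
Reactants: 16 (2E,4R)-2-methyl-4-[(2R,3R)-3-methyl-3-[(3E)-4-methyl-6-oxohex-3-en-1-yl]oxiran-2-yl]-4-(triethylsilyloxy)but-2-en-1-yl benzoate
Product: 19 (4R,5R,6R,7S,8R)-4,5-epoxy-6-(triethylsilyloxy)germacra-1(10)E,11-dien-8-ol, via allylzinc species 17 (not isolated), via zinc alkoxide 18 (not isolated)
Conditions: Pd(PPh3)4 (10 mol %), Et2Zn (3 equiv), THF, rt, 16 added slowly by syringe pump to about 0.002 mol/L; aq. NH4Cl
Reagents that add atoms: none
Why: Zerovalent palladium ionises the allylic benzoate to a π-allylpalladium species that Et2Zn transmetalates to the nucleophilic allylzinc 17, which adds through its γ-carbon C7 to the C8 aldehyde; the closest known reaction type is the palladium/diethylzinc umpolung allylation of aldehydes with allyl benzoates, which is precedented for closing ten-membered carbocycles of this class from open-chain allylic electrophile–aldehydes. The ten-membered ring closes in a 10-exo-trig addition, the twelve-membered alternative through C12 being excluded because the cyclic six-membered metal–oxygen transition state demands γ-attack. C7 and C8 are set together in the chair Zimmerman–Traxler transition state of the E allylzinc (C6 trans to C12), with C6 and C9 both pseudo-equatorial, which should give the target relationship in which O8 and C11 are syn along the ring. The sense at C7 is controlled by the C6 stereocentre: A1,3 strain with the C13 methyl group holds H6 in the alkene plane and C8 adds anti to the C6–OSiEt3 bond, on the face that carries C5 and that the tether can reach. The step needs allylation to win over ethyl transfer, enolisation of the β,γ-unsaturated aldehyde and dimerisation; fast transmetalation, the low basicity of organozincs and slow addition at high dilution should secure this, and the oxirane and silyl ether are inert to the neutral reagents.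

Step 14
Reactants: 19 (4R,5R,6R,7S,8R)-4,5-epoxy-6-(triethylsilyloxy)germacra-1(10)E,11-dien-8-ol
Product: 20 (4R,5R,6R,7S,8R)-4,5-epoxy-6-(triethylsilyloxy)germacr-1(10)E-en-8-ol
Conditions: H2 (1 atm), RhCl(PPh3)3 (cat.), benzene, rt
Reagents that add atoms: none
Why: Homogeneous hydrogenation with RhCl(PPh3)3 is highly sensitive to alkene substitution and should reduce the exocyclic 1,1-disubstituted alkene to the isopropyl group while the trisubstituted ring alkene, the oxirane and the silyl ether stay untouched; no stereocentre is formed.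

Step 15
Reactants: 21 isovanillic acid
Product: 23 3-(tert-butyldimethylsilyloxy)-4-methoxybenzoic acid, via bis-silyl derivative 22 (not isolated)
Conditions: t-BuMe2SiCl, imidazole, DMF, rt; then AcOH, THF, H2O, rt
Reagents that add atoms: tert-butyl(chloro)dimethylsilane, CC(C)(C)[Si](C)(C)Cl
Why: Exhaustive silylation followed by selective hydrolysis of the labile silyl ester leaves the phenol protected as its silyl ether, so that the acid cannot acylate itself.

Step 16
Reactants: 20 (4R,5R,6R,7S,8R)-4,5-epoxy-6-(triethylsilyloxy)germacr-1(10)E-en-8-ol; 23 3-(tert-butyldimethylsilyloxy)-4-methoxybenzoic acid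
Product: 24 (4R,5R,6R,7S,8R)-4,5-epoxy-6-(triethylsilyloxy)germacr-1(10)E-en-8-yl 3-(tert-butyldimethylsilyloxy)-4-methoxybenzoate
Conditions: DCC (N,N'-dicyclohexylcarbodiimide), DMAP, CH2Cl2, rt
Reagents that add atoms: none
Why: Steglich esterification (carbodiimide activation with DMAP as acyl-transfer catalyst) acylates the only free hydroxyl, the hindered secondary O8, under neutral conditions and with retention at C8.

Step 17
Reactants: 24 (4R,5R,6R,7S,8R)-4,5-epoxy-6-(triethylsilyloxy)germacr-1(10)E-en-8-yl 3-(tert-butyldimethylsilyloxy)-4-methoxybenzoate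
Product: 25 (4R,5R,6R,7R,8R)-4,5-epoxy-6-hydroxygermacr-1(10)E-en-8-yl 3-hydroxy-4-methoxybenzoate
Conditions: Bu4NF, AcOH, THF, 0 °C to rt
Reagents that add atoms: none
Why: Fluoride-mediated desilylation cleaves both the triethylsilyl ether and the aryl silyl ether, acetic acid buffering should suppress 1,3-acyl migration from O8 to O6 and alkoxide attack on the oxirane, and strong acid is avoided because the 4,5-epoxide of a germacr-1(10)-ene cyclises transannularly.

**Compound list**

1 | geranyl acetate, (2E)-3,7-dimethylocta-2,6-dien-1-yl acetate | CC(=O)OC/C=C(C)/CCC=C(C)C | starting material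
2 | (2E,6E)-8-hydroxy-3,7-dimethylocta-2,6-dien-1-yl acetate | CC(=O)OC/C=C(C)/CC/C=C(C)/CO | intermediate
3 | (2E,6E)-3,7-dimethyl-8-oxoocta-2,6-dien-1-yl acetate | CC(=O)OC/C=C(C)/CC/C=C(C)/C=O | intermediate
4 | (2E,6E)-3,7-dimethylnona-2,6,8-trien-1-yl acetate | CC(=O)OC/C=C(C)/CC/C=C(C)/C=C | intermediate
5 | (2E,6E)-3,7-dimethylnona-2,6,8-trien-1-ol | C=C/C(C)=C/CC/C(C)=C/CO | intermediate
6 | [(2R,3R)-3-methyl-3-[(3E)-4-methylhexa-3,5-dien-1-yl]oxiran-2-yl]methanol | C=C/C(C)=C/CC[C@@]1(C)O[C@@H]1CO | intermediate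
7 | (2S,3R)-3-methyl-3-[(3E)-4-methylhexa-3,5-dien-1-yl]oxirane-2-carbaldehyde | C=C/C(C)=C/CC[C@@]1(C)O[C@@H]1C=O | intermediate
8 | prop-2-yn-1-ol (propargyl alcohol) | C#CCO | starting material
9 | alkenylalane: dimethylaluminium (2E)-3-(dimethylalumanyl)-2-methylprop-2-en-1-olate | C[Al](C)OC/C(C)=C/[Al](C)C | intermediate
10 | (2E)-3-iodo-2-methylprop-2-en-1-ol | OC/C(C)=C/I | intermediate
11 | (2E)-3-iodo-2-methylprop-2-en-1-yl benzoate | O=C(OC/C(C)=C/I)c1ccccc1 | intermediate
12 | (2E,4R)-4-hydroxy-2-methyl-4-[(2R,3R)-3-methyl-3-[(3E)-4-methylhexa-3,5-dien-1-yl]oxiran-2-yl]but-2-en-1-yl benzoate | C=C/C(C)=C/CC[C@@]1(C)O[C@@H]1[C@H](O)/C=C(\C)COC(=O)c1ccccc1 | intermediate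
13 | (2E,4R)-2-methyl-4-[(2R,3R)-3-methyl-3-[(3E)-4-methylhexa-3,5-dien-1-yl]oxiran-2-yl]-4-(triethylsilyloxy)but-2-en-1-yl benzoate | C=C/C(C)=C/CC[C@@]1(C)O[C@@H]1[C@H](O[Si](CC)(CC)CC)/C=C(\C)COC(=O)c1ccccc1 | intermediate
14 | alkylborane: B-alkyl-9-borabicyclo[3.3.1]nonane from 13, boron on C8 | B1(CC/C(C)=C/CC[C@@]3(C)O[C@@H]3[C@H](O[Si](CC)(CC)CC)/C=C(\C)COC(=O)c3ccccc3)C2CCCC1CCC2 | intermediate
15 | (2E,4R)-4-[(2R,3R)-3-[(3E)-6-hydroxy-4-methylhex-3-en-1-yl]-3-methyloxiran-2-yl]-2-methyl-4-(triethylsilyloxy)but-2-en-1-yl benzoate | OCC/C(C)=C/CC[C@@]1(C)O[C@@H]1[C@H](O[Si](CC)(CC)CC)/C=C(\C)COC(=O)c1ccccc1 | intermediate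
16 | (2E,4R)-2-methyl-4-[(2R,3R)-3-methyl-3-[(3E)-4-methyl-6-oxohex-3-en-1-yl]oxiran-2-yl]-4-(triethylsilyloxy)but-2-en-1-yl benzoate | O=CC/C(C)=C/CC[C@@]1(C)O[C@@H]1[C@H](O[Si](CC)(CC)CC)/C=C(\C)COC(=O)c1ccccc1 | intermediate
17 | allylzinc species: ethyl(allyl)zinc from 16, zinc on C12 in place of the benzoate | O=CC/C(C)=C/CC[C@@]1(C)O[C@@H]1[C@H](O[Si](CC)(CC)CC)/C=C(\C)C[Zn]CC | intermediate
18 | zinc alkoxide: ethylzinc alkoxide of 19 | CC[Zn]O[C@@H]1C/C(C)=C/CC[C@@]2(C)O[C@@H]2[C@H](O[Si](CC)(CC)CC)[C@H]1C(C)=C | intermediate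
19 | (4R,5R,6R,7S,8R)-4,5-epoxy-6-(triethylsilyloxy)germacra-1(10)E,11-dien-8-ol | O[C@@H]1C/C(C)=C/CC[C@@]2(C)O[C@@H]2[C@H](O[Si](CC)(CC)CC)[C@H]1C(C)=C | intermediate
20 | (4R,5R,6R,7S,8R)-4,5-epoxy-6-(triethylsilyloxy)germacr-1(10)E-en-8-ol | O[C@@H]1C/C(C)=C/CC[C@@]2(C)O[C@@H]2[C@H](O[Si](CC)(CC)CC)[C@H]1C(C)C | intermediate
21 | isovanillic acid, 3-hydroxy-4-methoxybenzoic acid | COc1ccc(C(=O)O)cc1O | starting material
22 | bis-silyl derivative: tert-butyldimethylsilyl 3-(tert-butyldimethylsilyloxy)-4-methoxybenzoate | COc1ccc(C(=O)O[Si](C)(C)C(C)(C)C)cc1O[Si](C)(C)C(C)(C)C | intermediate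
23 | 3-(tert-butyldimethylsilyloxy)-4-methoxybenzoic acid | COc1ccc(C(=O)O)cc1O[Si](C)(C)C(C)(C)C | intermediate
24 | (4R,5R,6R,7S,8R)-4,5-epoxy-6-(triethylsilyloxy)germacr-1(10)E-en-8-yl 3-(tert-butyldimethylsilyloxy)-4-methoxybenzoate | COc1ccc(C(=O)O[C@@H]2C/C(C)=C/CC[C@@]3(C)O[C@@H]3[C@H](O[Si](CC)(CC)CC)[C@H]2C(C)C)cc1O[Si](C)(C)C(C)(C)C | intermediate
25 | (4R,5R,6R,7R,8R)-4,5-epoxy-6-hydroxygermacr-1(10)E-en-8-yl 3-hydroxy-4-methoxybenzoate; systematically (1R,2R,3R,4R,6E,10R)-2-hydroxy-6,10-dimethyl-3-(propan-2-yl)-11-oxabicyclo[8.1.0]undec-6-en-4-yl 3-hydroxy-4-methoxybenzoate | COc1ccc(C(=O)O[C@@H]2C/C(C)=C/CC[C@@]3(C)O[C@@H]3[C@H](O)[C@H]2C(C)C)cc1O | target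

**Step count and risks**

Total step count: 17. Longest linear sequence: 14 steps (steps 1–6, 9–14, 16 and 17).

The three steps most likely to fail:

1. Step 13 (ring closure). What may go wrong: ethyl transfer to or reduction of the aldehyde, migration of the β,γ-alkene into conjugation under the mildly basic zinc species before ring closure, intermolecular allylation at the concentration needed for a useful rate, or addition on the wrong face of the allyl unit. Fallback: the allyl nucleophile is generated instead by oxidative addition of CrCl2 (divalent chromium) to an allylic chloride, which is a neutral, non-basic Nozaki–Hiyama allylation with a tight chair transition state. The fallback sets out from 15. Methanolysis of the benzoate (K2CO3, MeOH) gives (2E,4R)-4-[(2R,3R)-3-[(3E)-6-hydroxy-4-methylhex-3-en-1-yl]-3-methyloxiran-2-yl]-2-methyl-4-(triethylsilyloxy)but-2-en-1-ol F1. Selective Corey–Kim chlorination of the allylic hydroxyl (N-chlorosuccinimide, Me2S, CH2Cl2, −20 °C to 0 °C; the non-allylic hydroxyl is returned on work-up) gives the chloro alcohol (3E)-6-[(2R,3R)-3-[(1R,2E)-4-chloro-3-methyl-1-(triethylsilyloxy)but-2-en-1-yl]-2-methyloxiran-2-yl]-3-methylhex-3-en-1-ol F2. Dess–Martin oxidation gives the chloro aldehyde (3E)-6-[(2R,3R)-3-[(1R,2E)-4-chloro-3-methyl-1-(triethylsilyloxy)but-2-en-1-yl]-2-methyloxiran-2-yl]-3-methylhex-3-enal F3. Slow addition of F3 to CrCl2 in THF at rt should close the ring, and the route is rejoined at 19.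

2. Step 9 (C6 stereocentre). What may go wrong: poor facial selectivity at the aldehyde, because Felkin–Anh addition and addition through a chromium chelate with the oxirane oxygen lead to opposite epimers. Fallback: the stereocentre is set by reduction instead of addition. The fallback sets out from 7 (with 11). The coupling mixture of 12 and its epimer (2E,4S)-4-hydroxy-2-methyl-4-[(2R,3R)-3-methyl-3-[(3E)-4-methylhexa-3,5-dien-1-yl]oxiran-2-yl]but-2-en-1-yl benzoate F4 is oxidised (Dess–Martin periodinane, pyridine) to the epoxy enone (2E)-2-methyl-4-[(2S,3R)-3-methyl-3-[(3E)-4-methylhexa-3,5-dien-1-yl]oxiran-2-yl]-4-oxobut-2-en-1-yl benzoate F5. Reduction with Zn(BH4)2 in Et2O at −20 °C, in which zinc chelates the carbonyl and oxirane oxygens and hydride is delivered to give the anti epoxy alcohol (a 1,2-reduction of the enone), should return the route at 12.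

3. Step 14 (hydrogenation). What may go wrong: over-reduction of the strained E ring alkene, or very slow reduction of the isopropenyl group, which is flanked by two substituted carbons. Fallback: the reduction is postponed and made hydroxyl-directed. The fallback sets out from 19. Esterification with 23 (DCC, DMAP) gives (4R,5R,6R,7S,8R)-4,5-epoxy-6-(triethylsilyloxy)germacra-1(10)E,11-dien-8-yl 3-(tert-butyldimethylsilyloxy)-4-methoxybenzoate F6. Desilylation (Bu4NF, AcOH, THF) gives (4R,5R,6R,7R,8R)-4,5-epoxy-6-hydroxygermacra-1(10)E,11-dien-8-yl 3-hydroxy-4-methoxybenzoate F7, in which the free O6–H is homoallylic to C11=C12 while O8 is acylated. Directed hydrogenation with [Ir(cod)(PCy3)(py)]PF6 and H2 in CH2Cl2 at low catalyst loading should then deliver hydrogen only to the isopropenyl group, and the route comes back at 25.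

**Further compounds**

F1 | step 13 | (2E,4R)-4-[(2R,3R)-3-[(3E)-6-hydroxy-4-methylhex-3-en-1-yl]-3-methyloxiran-2-yl]-2-methyl-4-(triethylsilyloxy)but-2-en-1-ol | OCC/C(C)=C/CC[C@@]1(C)O[C@@H]1[C@H](O[Si](CC)(CC)CC)/C=C(\C)CO
F2 | step 13 | (3E)-6-[(2R,3R)-3-[(1R,2E)-4-chloro-3-methyl-1-(triethylsilyloxy)but-2-en-1-yl]-2-methyloxiran-2-yl]-3-methylhex-3-en-1-ol | OCC/C(C)=C/CC[C@@]1(C)O[C@@H]1[C@H](O[Si](CC)(CC)CC)/C=C(\C)CCl
F3 | step 13 | (3E)-6-[(2R,3R)-3-[(1R,2E)-4-chloro-3-methyl-1-(triethylsilyloxy)but-2-en-1-yl]-2-methyloxiran-2-yl]-3-methylhex-3-enal | O=CC/C(C)=C/CC[C@@]1(C)O[C@@H]1[C@H](O[Si](CC)(CC)CC)/C=C(\C)CCl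
F4 | step 9 | (2E,4S)-4-hydroxy-2-methyl-4-[(2R,3R)-3-methyl-3-[(3E)-4-methylhexa-3,5-dien-1-yl]oxiran-2-yl]but-2-en-1-yl benzoate | C=C/C(C)=C/CC[C@@]1(C)O[C@@H]1[C@@H](O)/C=C(\C)COC(=O)c1ccccc1
F5 | step 9 | (2E)-2-methyl-4-[(2S,3R)-3-methyl-3-[(3E)-4-methylhexa-3,5-dien-1-yl]oxiran-2-yl]-4-oxobut-2-en-1-yl benzoate | C=C/C(C)=C/CC[C@@]1(C)O[C@@H]1C(=O)/C=C(\C)COC(=O)c1ccccc1
F6 | step 14 | (4R,5R,6R,7S,8R)-4,5-epoxy-6-(triethylsilyloxy)germacra-1(10)E,11-dien-8-yl 3-(tert-butyldimethylsilyloxy)-4-methoxybenzoate | COc1ccc(C(=O)O[C@@H]2C/C(C)=C/CC[C@@]3(C)O[C@@H]3[C@H](O[Si](CC)(CC)CC)[C@H]2C(C)=C)cc1O[Si](C)(C)C(C)(C)C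
F7 | step 14 | (4R,5R,6R,7R,8R)-4,5-epoxy-6-hydroxygermacra-1(10)E,11-dien-8-yl 3-hydroxy-4-methoxybenzoate | COc1ccc(C(=O)O[C@@H]2C/C(C)=C/CC[C@@]3(C)O[C@@H]3[C@H](O)[C@H]2C(C)=C)cc1O
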